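**Strategy.** The bicyclo[3.2.1]octenone is unlocked at C4–C5 (aldol), leaving a cyclopentanone (ring C1–C7–C6–C5–C8) on which aryl at C6, methyl at C7 and allyl at C1 sit on alternating faces. The key step uses exactly this alternation: Me2CuLi delivers methyl to C7 anti to the C6 aryl group, and the enolate so formed is allylated at C1 anti to the new methyl, giving two C–C bonds, two stereocentres and the quaternary bridgehead in one pot. Its precursor is an (S)-4-arylcyclopent-2-enone carrying at C1 a cis-configured C2=C3(OMe)–C4 acetal arm, a cross-conjugated, electron-rich spectator that later supplies the six-membered ring.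

Key step: step 7

Remarks and assumptions
- Locants C1–C8 are those of the target core: C1 allyl bridgehead, C2=C3(OMe), C4 CH(OAc), C5 OMe bridgehead, C6 CH(aryl), C7 CH(CH3), C8 C=O. They are kept for the same carbons in all earlier compounds; systematic names in the compound list use their own ring locants. Ar = 3,4-dimethoxyphenyl.
- The hydroxylation product of step 8 is drawn with OH trans to the C6 aryl group, the expected major epimer. Either C5 epimer serves, because C5 becomes an enolate carbon again in step 11.
- Reagent 10 is charged as a freshly prepared ethereal solution; its preparation is not counted as a step.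
- "Exo" at C4 means the face of the six-membered ring that carries the C8 carbonyl bridge.

**Step 1**
Reactants: 1 (S)-4-[(tert-butyldimethylsilyl)oxy]cyclopent-2-en-1-one; 2 (3,4-dimethoxyphenyl)magnesium bromide
Product: 3 (3R,4S)-4-[(tert-butyldimethylsilyl)oxy]-3-(3,4-dimethoxyphenyl)cyclopentan-1-one (aryl trans to silyloxy)
Conditions: 2 (1.3 equiv), CuBr·SMe2 (10 mol%), THF, −78 °C; aq NH4Cl
Reagents that add atoms: none
Why: Copper-catalysed conjugate addition of the aryl Grignard reagent (organocuprate 1,4-addition) takes place on the face opposite the silyloxy group, so the aryl-bearing stereocentre (later C6) is set by 1,2-induction from the purchased (S) centre, and at −78 °C the adduct keeps its silyloxy group until the aqueous quench.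

**Step 2**
Reactants: 3 (3R,4S)-4-[(tert-butyldimethylsilyl)oxy]-3-(3,4-dimethoxyphenyl)cyclopentan-1-one
Product: 4 (S)-4-(3,4-dimethoxyphenyl)cyclopent-2-en-1-one
Conditions: DBU (1.2 equiv), CH2Cl2, 0 °C, 30 min
Reagents that add atoms: none
Why: E1cB β-elimination of the silanolate can place the double bond only between the carbons that bore H and OSi, which gives the 4-aryl enone regiospecifically, and the short, cold exposure to base is chosen to spare the benzylic γ-hydrogen and thus the stereocentre.

**Step 3**
Reactants: 4 (S)-4-(3,4-dimethoxyphenyl)cyclopent-2-en-1-one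
Product: 5 (S)-4-(3,4-dimethoxyphenyl)-2-iodocyclopent-2-en-1-one
Conditions: I2, pyridine, CH2Cl2, 0 °C → rt
Reagents that add atoms: iodine, II
Why: α-Iodination of the enone by a Baylis–Hillman-type addition–elimination (pyridine adds conjugately, the enolate is iodinated, pyridine is expelled) touches only the enone α-carbon and leaves the stereocentre and the dimethoxyarene alone.

**Step 4**
Reactants: 6 3,3-diethoxyprop-1-yne
Product: 7 (E)-3,3-diethoxy-1-iodo-2-methoxyprop-1-ene (iodine cis to the acetal carbon)
Conditions: I(py)2BF4, HBF4·OEt2, MeOH (5 equiv), CH2Cl2, −60 → 0 °C, dark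
Reagents that add atoms: bis(pyridine)iodonium tetrafluoroborate, [I+].c1ccncc1.c1ccncc1.F[B-](F)(F)F; methanol, CO
Why: Anti iodo-alkoxylation of an alkyne: the iodonium reagent forms a bridged iodonium ion, methanol opens it from the opposite side at the internal carbon (the only one that can carry charge as a secondary vinyl cation), so iodine ends trans to OMe and cis to the acetal carbon, while the cold, pyridinium-buffered medium is too weakly acidic to exchange the acetal or add a second methanol.

**Step 5**
Reactants: 7 (E)-3,3-diethoxy-1-iodo-2-methoxyprop-1-ene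
Product: 8 2-[(E)-3,3-diethoxy-2-methoxyprop-1-en-1-yl]-4,4,5,5-tetramethyl-1,3,2-dioxaborolane (boron cis to the acetal carbon)
Conditions: B2pin2, PdCl2(PPh3)2 (3 mol%), PPh3, KOPh, toluene, 50 °C
Reagents that add atoms: bis(pinacolato)diboron, CC1(C)OB(OC1(C)C)B1OC(C)(C)C(C)(C)O1
Why: Miyaura borylation of a 1-alkenyl iodide (oxidative addition to zerovalent palladium, transmetalation with the phenoxide-activated diboron, reductive elimination) keeps the double-bond geometry and avoids a β-methoxyvinyl lithium or zinc species, which would lose methoxide by anti elimination.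

**Step 6**
Reactants: 5 (S)-4-(3,4-dimethoxyphenyl)-2-iodocyclopent-2-en-1-one; 8 2-[(E)-3,3-diethoxy-2-methoxyprop-1-en-1-yl]-4,4,5,5-tetramethyl-1,3,2-dioxaborolane
Product: 9 (S)-2-[(E)-3,3-diethoxy-2-methoxyprop-1-en-1-yl]-4-(3,4-dimethoxyphenyl)cyclopent-2-en-1-one
Conditions: PdCl2(dppf) (5 mol%), AsPh3 (10 mol%), aq K3PO4, THF, rt, degassed
Reagents that add atoms: none
Why: Suzuki–Miyaura coupling of an α-iodoenone with an alkenylboronate at room temperature joins C1 to C2 with retention at both sp2 carbons, and the weak aqueous base should leave the acetal, the enol ether and the base-sensitive benzylic stereocentre untouched.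

**Step 7**
Reactants: 9 (S)-2-[(E)-3,3-diethoxy-2-methoxyprop-1-en-1-yl]-4-(3,4-dimethoxyphenyl)cyclopent-2-en-1-one; 10 lithium dimethylcuprate; 11 allyl bromide
Product: 13 (2S,3R,4S)-2-allyl-2-[(E)-3,3-diethoxy-2-methoxyprop-1-en-1-yl]-4-(3,4-dimethoxyphenyl)-3-methylcyclopentan-1-one, via lithium enolate 12 (not isolated)
Conditions: 10 (1.5 equiv), Et2O, −78 → −40 °C; then HMPA, 11 (5 equiv), −78 → −20 °C
Reagents that add atoms: none
Why: Me2CuLi forms a π-complex with the ring enone and adds oxidatively at the β-carbon C7 to a trivalent copper intermediate, whose reductive elimination makes the C7–CH3 bond and leaves the lithium enolate O–C8=C1 (12), conjugated with C2=C3; this enolate then displaces bromide from allyl bromide at C1 in an SN2 step assisted by HMPA. The closest known reaction type is the three-component coupling of cyclopentenones by cuprate conjugate addition and enolate alkylation, in which each new group enters trans to its neighbour. No ring is closed. C7 is controlled by the adjacent C6 aryl group, which shields one face of the flat enone so that methyl enters anti to it, and C1 is controlled by the new C7 methyl group, anti to which allyl enters, leaving the C2–C4 arm cis to methyl as the later bridge requires. The step needs 1,4-addition to the ring enone only, secured because the arm sits on the α-carbon, is cross-conjugated with the carbonyl group and is an electron-rich enol ether without an acceptor position; it needs α- over γ- and C- over O-allylation, secured by the fully substituted, methoxy-bearing γ-carbon C3 and the soft bromide; and it needs the enolate to stay on the C1 side, secured by low temperature and excess allyl bromide.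

**Step 8**
Reactants: 13 (2S,3R,4S)-2-allyl-2-[(E)-3,3-diethoxy-2-methoxyprop-1-en-1-yl]-4-(3,4-dimethoxyphenyl)-3-methylcyclopentan-1-one
Product: 15 (2S,3R,4S,5S)-2-allyl-2-[(E)-3,3-diethoxy-2-methoxyprop-1-en-1-yl]-4-(3,4-dimethoxyphenyl)-5-hydroxy-3-methylcyclopentan-1-one, via potassium enolate 14 (not isolated)
Conditions: KN(SiMe3)2, THF, −78 °C; then 2-(phenylsulfonyl)-3-phenyloxaziridine, −78 °C; AcOH
Reagents that add atoms: 2-(phenylsulfonyl)-3-phenyloxaziridine, O=S(=O)(c1ccccc1)N1OC1c1ccccc1
Why: Davis oxidation: the enolate, which can form only towards C5 because C1 is quaternary, attacks the oxaziridine oxygen, and this oxidant reacts with the enolate alone and spares the enol ether and the terminal alkene, which a peracid would not; the hydroxyl group should enter trans to the C6 aryl group.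

**Step 9**
Reactants: 15 (2S,3R,4S,5S)-2-allyl-2-[(E)-3,3-diethoxy-2-methoxyprop-1-en-1-yl]-4-(3,4-dimethoxyphenyl)-5-hydroxy-3-methylcyclopentan-1-one
Product: 16 (2S,3R,4S,5S)-2-allyl-2-[(E)-3,3-diethoxy-2-methoxyprop-1-en-1-yl]-4-(3,4-dimethoxyphenyl)-5-methoxy-3-methylcyclopentan-1-one
Conditions: MeI, Ag2O, 4 Å MS, MeCN, rt, dark
Reagents that add atoms: iodomethane, CI
Why: Purdie methylation etherifies the α-hydroxy ketone under neutral conditions, so that neither enolisation with C-methylation nor α-ketol rearrangement should compete.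

**Step 10**
Reactants: 16 (2S,3R,4S,5S)-2-allyl-2-[(E)-3,3-diethoxy-2-methoxyprop-1-en-1-yl]-4-(3,4-dimethoxyphenyl)-5-methoxy-3-methylcyclopentan-1-one
Product: 17 (E)-3-[(1S,2R,3S,4S)-1-allyl-3-(3,4-dimethoxyphenyl)-4-methoxy-2-methyl-5-oxocyclopentyl]-2-methoxyprop-2-enal
Conditions: PPTS, acetone/H2O (10:1), rt
Reagents that add atoms: water, O
Why: Acid-catalysed hydrolysis of the allylic diethyl acetal through an alkenyl-stabilised oxocarbenium ion is far faster than protonation of the enol ether at C2, which would put positive charge next to the acetal carbon, and the 2-methoxy enal formed is deactivated towards further hydrolysis.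

**Step 11**
Reactants: 17 (E)-3-[(1S,2R,3S,4S)-1-allyl-3-(3,4-dimethoxyphenyl)-4-methoxy-2-methyl-5-oxocyclopentyl]-2-methoxyprop-2-enal
Product: 19 (1S,4S,5S,6S,7R)-1-allyl-6-(3,4-dimethoxyphenyl)-4-hydroxy-3,5-dimethoxy-7-methylbicyclo[3.2.1]oct-2-en-8-one (exo alcohol), via lithium enolate 18 (not isolated)
Conditions: LiN(SiMe3)2, THF, −78 °C; AcOH, −78 °C
Reagents that add atoms: none
Why: Intramolecular aldol addition, 6-(enolendo)-exo-trig: the C5 enolate (the only enolisable position) can reach the aldehyde only on the face that carries the arm, which fixes C5, and in the closed, lithium-bridged Zimmerman–Traxler-type transition state the aldehyde oxygen lies gauche to C8, which places the C4 hydroxyl exo, while the cold quench prevents retro-aldol equilibration.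

**Step 12**
Reactants: 19 (1S,4S,5S,6S,7R)-1-allyl-6-(3,4-dimethoxyphenyl)-4-hydroxy-3,5-dimethoxy-7-methylbicyclo[3.2.1]oct-2-en-8-one
Product: 20 (1S,4S,5S,6S,7R)-1-allyl-6-(3,4-dimethoxyphenyl)-3,5-dimethoxy-7-methyl-8-oxobicyclo[3.2.1]oct-2-en-4-yl acetate (CNP0221003.1)
Conditions: Ac2O, pyridine, DMAP (cat.), CH2Cl2, 0 °C → rt
Reagents that add atoms: acetic anhydride, CC(=O)OC(C)=O
Why: DMAP-catalysed acyl transfer acetylates the only free hydroxyl group with retention at C4.

**Compound list**

1 | (S)-4-[(tert-butyldimethylsilyl)oxy]cyclopent-2-en-1-one | O=C1C=C[C@@H](O[Si](C)(C)C(C)(C)C)C1 | starting material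
2 | (3,4-dimethoxyphenyl)magnesium bromide (THF solution) | COc1ccc([Mg]Br)cc1OC | starting material
3 | (3R,4S)-4-[(tert-butyldimethylsilyl)oxy]-3-(3,4-dimethoxyphenyl)cyclopentan-1-one | O=C1C[C@H](c2ccc(OC)c(OC)c2)[C@@H](O[Si](C)(C)C(C)(C)C)C1 | intermediate
4 | (S)-4-(3,4-dimethoxyphenyl)cyclopent-2-en-1-one | O=C1C[C@H](c2ccc(OC)c(OC)c2)C=C1 | intermediate
5 | (S)-4-(3,4-dimethoxyphenyl)-2-iodocyclopent-2-en-1-one | O=C1C[C@H](c2ccc(OC)c(OC)c2)C=C1I | intermediate
6 | 3,3-diethoxyprop-1-yne | C#CC(OCC)OCC | starting material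
7 | (E)-3,3-diethoxy-1-iodo-2-methoxyprop-1-ene | CCOC(OCC)/C(OC)=C\I | intermediate
8 | 2-[(E)-3,3-diethoxy-2-methoxyprop-1-en-1-yl]-4,4,5,5-tetramethyl-1,3,2-dioxaborolane | CCOC(OCC)/C(OC)=C\B1OC(C)(C)C(C)(C)O1 | intermediate
9 | (S)-2-[(E)-3,3-diethoxy-2-methoxyprop-1-en-1-yl]-4-(3,4-dimethoxyphenyl)cyclopent-2-en-1-one (key-step precursor) | CCOC(OCC)/C(OC)=C\C1=C[C@@H](c2ccc(OC)c(OC)c2)CC1=O | intermediate
10 | lithium dimethylcuprate | [Li+].C[Cu-]C | starting material
11 | allyl bromide | C=CCBr | starting material
12 | lithium C8=C1 enolate formed from 9 by methyl addition at C7 (not isolated) | [Li+].[O-]C1=C(/C=C(OC)\C(OCC)OCC)[C@H](C)[C@@H](c2ccc(OC)c(OC)c2)C1 | intermediate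
13 | (2S,3R,4S)-2-allyl-2-[(E)-3,3-diethoxy-2-methoxyprop-1-en-1-yl]-4-(3,4-dimethoxyphenyl)-3-methylcyclopentan-1-one (key-step product) | C=CC[C@@]1(/C=C(OC)\C(OCC)OCC)[C@H](C)[C@@H](c2ccc(OC)c(OC)c2)CC1=O | intermediate
14 | potassium C8=C5 enolate of 13 (not isolated) | [K+].[O-]C1=C[C@H](c2ccc(OC)c(OC)c2)[C@@H](C)[C@@]1(CC=C)/C=C(OC)\C(OCC)OCC | intermediate
15 | (2S,3R,4S,5S)-2-allyl-2-[(E)-3,3-diethoxy-2-methoxyprop-1-en-1-yl]-4-(3,4-dimethoxyphenyl)-5-hydroxy-3-methylcyclopentan-1-one | C=CC[C@@]1(/C=C(OC)\C(OCC)OCC)[C@H](C)[C@@H](c2ccc(OC)c(OC)c2)[C@H](O)C1=O | intermediate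
16 | (2S,3R,4S,5S)-2-allyl-2-[(E)-3,3-diethoxy-2-methoxyprop-1-en-1-yl]-4-(3,4-dimethoxyphenyl)-5-methoxy-3-methylcyclopentan-1-one | C=CC[C@@]1(/C=C(OC)\C(OCC)OCC)[C@H](C)[C@@H](c2ccc(OC)c(OC)c2)[C@H](OC)C1=O | intermediate
17 | (E)-3-[(1S,2R,3S,4S)-1-allyl-3-(3,4-dimethoxyphenyl)-4-methoxy-2-methyl-5-oxocyclopentyl]-2-methoxyprop-2-enal | C=CC[C@@]1(/C=C(OC)\C=O)[C@H](C)[C@@H](c2ccc(OC)c(OC)c2)[C@H](OC)C1=O | intermediate
18 | lithium C8=C5 enolate of 17 (not isolated) | [Li+].[O-]C1=C(OC)[C@H](c2ccc(OC)c(OC)c2)[C@@H](C)[C@@]1(CC=C)/C=C(OC)\C=O | intermediate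
19 | (1S,4S,5S,6S,7R)-1-allyl-6-(3,4-dimethoxyphenyl)-4-hydroxy-3,5-dimethoxy-7-methylbicyclo[3.2.1]oct-2-en-8-one | C=CC[C@]12C=C(OC)[C@H](O)[C@](OC)(C1=O)[C@H](c1ccc(OC)c(OC)c1)[C@H]2C | intermediate
20 | (1S,4S,5S,6S,7R)-1-allyl-6-(3,4-dimethoxyphenyl)-3,5-dimethoxy-7-methyl-8-oxobicyclo[3.2.1]oct-2-en-4-yl acetate | C=CC[C@]12C=C(OC)[C@H](OC(C)=O)[C@](OC)(C1=O)[C@H](c1ccc(OC)c(OC)c1)[C@H]2C | target

**Totals and risks**

Total steps: 12. Longest linear sequence: 10 steps (1 → 3 → 4 → 5 → 9 → 13 → 15 → 16 → 17 → 19 → 20); the side branch 6 → 7 → 8 joins at step 6.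

Steps most likely to fail:

1. Step 7 (key step). The copper-containing lithium enolate may alkylate too slowly. Proton transfer would then move the enolate to the C5 side, and allylation would be spread over C1, C5 and oxygen. Fallback, from 9 back to 13: after the same Me2CuLi addition the enolate is acylated on oxygen with allyl chloroformate (THF/HMPA, −78 °C) to give the allyl enol carbonate F1, which fixes the enolate regiochemistry in an isolable compound. Catalytic Pd(PPh3)4 (zerovalent palladium) in THF at room temperature then triggers the decarboxylative Tsuji allylation. The π-allylpalladium cation and the enolate should recombine at C1 on the face anti to the C7 methyl group and give 13 with loss of CO2.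

2. Step 4. The electrophilic addition may not stop at the enol ether stage, may leak to the other regioisomer, or may be outrun by iodination of the acetylenic C–H bond. Fallback, from 6 back to 7, built on a syn addition and two stereoretentive exchanges instead of one anti addition: 6 is C-silylated (n-BuLi, Me3SiCl, THF, −78 °C) to the silylalkyne F2. Copper-catalysed borylcupration–protonation (B2pin2, CuCl, NaOt-Bu, Xantphos, MeOH, THF) adds boron and hydrogen syn, with boron at C3, the carbon β to both silicon and the acetal oxygens. This gives the vinylboronate F3 with silicon cis to the acetal carbon. Chan–Lam-type etherification (Cu(OAc)2, Et3N, MeOH, air) replaces boron by OMe with retention and gives the vinylsilane F4. Iododesilylation (NIS, MeCN, 0 °C) replaces silicon by iodine with retention and delivers 7.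

3. Step 11. Closure through an open, non-chelated transition state, with the aldehyde oxygen anti to C8, would place the C4 oxygen on the endo face. Fallback, from 17 back to 20: the endo alcohol F5 obtained in that case is not discarded. Mitsunobu esterification (PPh3, DIAD, AcOH, toluene, 0 °C → rt) displaces the activated allylic C4–O bond with inversion. Acetate approaches from the C8 face and gives 20 directly, so step 12 is not needed.

**Further compounds**

F1 | step 7 | allyl (3R,4S)-2-[(E)-3,3-diethoxy-2-methoxyprop-1-en-1-yl]-4-(3,4-dimethoxyphenyl)-3-methylcyclopent-1-en-1-yl carbonate | C=CCOC(=O)OC1=C(/C=C(OC)\C(OCC)OCC)[C@H](C)[C@@H](c2ccc(OC)c(OC)c2)C1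
F2 | step 4 | (3,3-diethoxyprop-1-yn-1-yl)trimethylsilane | C[Si](C)(C)C#CC(OCC)OCC
F3 | step 4 | 2-[(Z)-3,3-diethoxy-1-(trimethylsilyl)prop-1-en-2-yl]-4,4,5,5-tetramethyl-1,3,2-dioxaborolane | CCOC(OCC)/C(B1OC(C)(C)C(C)(C)O1)=C\[Si](C)(C)C
F4 | step 4 | (E)-(3,3-diethoxy-2-methoxyprop-1-en-1-yl)trimethylsilane | CCOC(OCC)/C(OC)=C\[Si](C)(C)C
F5 | step 11 | (1S,4R,5S,6S,7R)-1-allyl-6-(3,4-dimethoxyphenyl)-4-hydroxy-3,5-dimethoxy-7-methylbicyclo[3.2.1]oct-2-en-8-one (endo alcohol) | C=CC[C@]12C=C(OC)[C@@H](O)[C@](OC)(C1=O)[C@H](c1ccc(OC)c(OC)c1)[C@H]2C
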